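**Plan**
- Labels: flavone numbering for rings A and C (O1 to C8a) and ring B (C1' to C6'); the side chain on C8 is C1'' to C6''; the only stereocentre, C2'', is R.
- Retrosynthetic cuts: O1–C2 of ring C (back to an ynone), C4–C4a (ring A aryllithium plus a ring B propynal), C2''–isopropenyl (back to a boronate), then C8–C1'' and C2''–C3'' together.
- Enabling feature: C2'' is a CH between C1''H2 on C8 of ring A and C3''H2 of the chain, so C1''–C2'' can come from a vinyl group across which the ring A aryl and the C3'' alkyl group are added.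
- Forward order: side chain onto a symmetric ring A bromide first, then isopropenyl, then ring B through the ynone; ring C closes last through O8a while O5 is still silylated, which fixes the 8-substitution.
- Stereochemistry: C2'' is set by the chiral Mandyphos ligand in the palladium-induced 1,2-metallate shift and carried over with retention in the Zweifel olefination.

Key step: step 7

Remark: the vinyllithium solution 10 is used as prepared and contains LiBr; the Mandyphos antipode that gives the R boronate is fixed in a trial run.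

**Step 1**
Reactants: 1 phloroglucinol
Product: 2 3,5-bis(methoxymethoxy)phenol
Conditions: MOMCl (2.0 equiv), i-Pr2NEt (2.2 equiv), DMF, 0 °C to rt; chromatography
Reagents that add atoms: chloromethyl methyl ether, COCCl
Why: Williamson-type O-alkylation of the threefold symmetric triol should give the bis-ether as the main part of a statistical mixture, which is tolerable at the first step from a cheap material because the mono- and tris-ethers are separable and can be recycled.

**Step 2**
Reactants: 2 3,5-bis(methoxymethoxy)phenol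
Product: 3 [3,5-bis(methoxymethoxy)phenoxy]triisopropylsilane
Conditions: TIPSCl (1.2 equiv), imidazole (2.5 equiv), DMF, rt
Reagents that add atoms: triisopropylsilyl chloride, CC(C)[Si](Cl)(C(C)C)C(C)C
Why: Imidazole-promoted silyl ether formation at the remaining phenol installs a bulky group that shields its two ortho positions and later distinguishes O5 from O7 and O8a.

**Step 3**
Reactants: 3 [3,5-bis(methoxymethoxy)phenoxy]triisopropylsilane
Product: 5 2-bromo-1,3-bis(methoxymethoxy)-5-(triisopropylsilyloxy)benzene, via aryllithium 4 (not isolated)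
Conditions: n-BuLi (1.1 equiv), THF, 0 °C; then BrCl2C–CCl2Br, −78 °C to rt
Reagents that add atoms: 1,2-dibromo-1,1,2,2-tetrachloroethane, BrC(Cl)(Cl)C(Cl)(Cl)Br
Why: Directed ortho-metalation takes place at the position flanked by both MOM ethers, the other two ring positions being screened by the silyl ether, and the aryllithium is brominated by the positive-bromine donor.

**Step 4**
Reactants: 6 2-methylbut-3-en-2-ol
Product: 7 triethyl[(2-methylbut-3-en-2-yl)oxy]silane
Conditions: TESOTf (1.1 equiv), 2,6-lutidine (1.5 equiv), CH2Cl2, 0 °C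
Reagents that add atoms: triethylsilyl trifluoromethanesulfonate, CC[Si](CC)(CC)OS(=O)(=O)C(F)(F)F
Why: Silyl triflate silylation is the standard way to cap a hindered tertiary alcohol, which would otherwise consume organolithium reagent and chelate boron in the later steps.

**Step 5**
Reactants: 7 triethyl[(2-methylbut-3-en-2-yl)oxy]silane
Product: 8 2-[3-methyl-3-(triethylsilyloxy)butyl]-4,4,5,5-tetramethyl-1,3,2-dioxaborolane
Conditions: pinacolborane (1.2 equiv), [Ir(cod)Cl]2 (1.5 mol%), dppm (3 mol%), CH2Cl2, rt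
Reagents that add atoms: pinacolborane, [H]B1OC(C)(C)C(C)(C)O1
Why: Iridium-catalysed hydroboration of a terminal alkene with pinacolborane is anti-Markovnikov and should give the primary boronate even next to the quaternary carbon.

**Step 6**
Reactants: 9 vinyl bromide
Product: 10 vinyllithium (titrated ethereal solution)
Conditions: t-BuLi (2.0 equiv), Et2O, −78 °C
Reagents that add atoms: tert-butyllithium, [Li]C(C)(C)C
Why: Bromine–lithium exchange gives the alkenyllithium and the second equivalent of t-BuLi destroys the tert-butyl bromide formed, so no alkyllithium is left to compete for boron.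

**Step 7**
Reactants: 8 2-[3-methyl-3-(triethylsilyloxy)butyl]-4,4,5,5-tetramethyl-1,3,2-dioxaborolane; 10 vinyllithium; 5 2-bromo-1,3-bis(methoxymethoxy)-5-(triisopropylsilyloxy)benzene
Product: 12 2-[(2R)-1-[2,6-bis(methoxymethoxy)-4-(triisopropylsilyloxy)phenyl]-5-methyl-5-(triethylsilyloxy)hexan-2-yl]-4,4,5,5-tetramethyl-1,3,2-dioxaborolane, via lithium vinylborate 11 (not isolated)
Conditions: 8, 10 (1.0 equiv), Et2O, 0 °C to rt, solvent changed to THF; then 5 (1.0 equiv), Pd(OAc)2 (3 mol%), Mandyphos ligand 1,1'-bis[bis(4-methoxy-3,5-dimethylphenyl)phosphino]-2,2'-bis[α-(dimethylamino)benzyl]ferrocene (3.6 mol%, antipode giving R), NaOTf (3 equiv), THF, 60 °C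
Reagents that add atoms: none
Why: Zerovalent palladium formed from Pd(OAc)2 and the ligand inserts into the C–Br bond of 5, NaOTf exchanges bromide for triflate, and the cationic aryl complex of divalent palladium binds the vinyl group of 11, whereupon the alkyl group shifts from boron to the α-carbon as palladium bonds to the β-carbon and reductive elimination forms C8–C1''. The closest known reaction type is the palladium/Mandyphos-catalysed enantioselective conjunctive cross-coupling of vinylboron ate complexes with aryl halides and triflates, applied here to a bromide with two ortho ether groups. No ring closes; the two skeletal bonds C8–C1'' and C2''–C3'' form in one operation and boron stays on C2''. The stereocentre C2'' is controlled by the ligand, which differentiates the two faces of the bound vinyl group during the 1,2-metallate shift, and the sense is checked by oxidising a sample to the carbinol. The step needs the metallate-shift pathway to win over direct transfer of the vinyl or alkyl group to palladium and over halide inhibition, which the four-coordinate pinacol boronate, the triflate additive (it also takes up the LiBr carried in with 10) and the small MOM ethers should secure, while the symmetric substitution of 5 leaves no regiochemical choice on the ring.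

**Step 8**
Reactants: 12 the R secondary boronate
Product: 13 2-[(2R)-1-[3-bromo-2,6-bis(methoxymethoxy)-4-(triisopropylsilyloxy)phenyl]-5-methyl-5-(triethylsilyloxy)hexan-2-yl]-4,4,5,5-tetramethyl-1,3,2-dioxaborolane
Conditions: NBS (1.0 equiv), CH2Cl2, −78 to −30 °C
Reagents that add atoms: N-bromosuccinimide, O=C1CCC(=O)N1Br
Why: Electrophilic aromatic bromination of the trioxygenated ring at one of its two equivalent free positions proceeds under neutral conditions that leave the acetals, silyl ethers and boronate alone, and it is placed before the alkene exists.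

**Step 9**
Reactants: 13 the brominated R boronate
Product: 16 2-bromo-3,5-bis(methoxymethoxy)-4-[(2R)-5-methyl-2-(prop-1-en-2-yl)-5-(triethylsilyloxy)hexyl]-1-(triisopropylsilyloxy)benzene, via lithium isopropenylborate 14 (not isolated), via iodoalkyl boronate 15 (not isolated)
Conditions: 2-bromopropene (1.3 equiv), t-BuLi (2.4 equiv), Et2O, −78 °C; 13, THF, −78 °C; I2 (1.3 equiv), THF, −78 °C; NaOMe (3 equiv), MeOH, −78 to 0 °C
Reagents that add atoms: 2-bromopropene, C=C(C)Br (converted in the flask into isopropenyllithium, [Li]C(C)=C)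
Why: In this Zweifel olefination the alkenyllithium adds to boron, iodine triggers the 1,2-shift of the secondary alkyl group with retention at C2'', and methoxide induces anti elimination of boron and iodide to the 1,1-disubstituted alkene, ate-complex formation at −78 °C being faster than exchange at the hindered ring bromide.

**Step 10**
Reactants: 17 2,4-dihydroxybenzaldehyde
Product: 18 2,4-bis(methoxymethoxy)benzaldehyde
Conditions: MOMCl (3 equiv), i-Pr2NEt (4 equiv), CH2Cl2, 0 °C to reflux
Reagents that add atoms: chloromethyl methyl ether, COCCl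
Why: Williamson-type acetal ether formation protects both phenols, the hydrogen-bonded ortho hydroxyl needing the excess reagent and gentle heating.

**Step 11**
Reactants: 18 2,4-bis(methoxymethoxy)benzaldehyde
Product: 19 1-ethynyl-2,4-bis(methoxymethoxy)benzene
Conditions: dimethyl (1-diazo-2-oxopropyl)phosphonate (1.3 equiv), K2CO3 (2 equiv), MeOH, rt
Reagents that add atoms: dimethyl (1-diazo-2-oxopropyl)phosphonate, CC(=O)C(=[N+]=[N-])P(=O)(OC)OC
Why: The Ohira–Bestmann variant of the Seyferth–Gilbert homologation converts an aryl aldehyde into the terminal alkyne under mild base that the acetals tolerate.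

**Step 12**
Reactants: 19 1-ethynyl-2,4-bis(methoxymethoxy)benzene
Product: 22 3-[2,4-bis(methoxymethoxy)phenyl]prop-2-ynal, via lithium acetylide 20 (not isolated), via lithium hemiaminolate 21 (not isolated)
Conditions: n-BuLi (1.05 equiv), THF, −78 °C; DMF (2 equiv), −78 to 0 °C; poured into aq KH2PO4
Reagents that add atoms: N,N-dimethylformamide, CN(C)C=O
Why: Formylation of a lithium acetylide with DMF gives the ynal after a buffered reverse quench, which keeps the liberated dimethylamine from adding to the triple bond.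

**Step 13**
Reactants: 16 the isopropenyl aryl bromide; 22 3-[2,4-bis(methoxymethoxy)phenyl]prop-2-ynal
Product: 24 1-[2,4-bis(methoxymethoxy)-3-[(2R)-5-methyl-2-(prop-1-en-2-yl)-5-(triethylsilyloxy)hexyl]-6-(triisopropylsilyloxy)phenyl]-3-[2,4-bis(methoxymethoxy)phenyl]prop-2-yn-1-ol (both carbinol epimers), via aryllithium 23 (not isolated)
Conditions: n-BuLi (1.05 equiv), THF, −78 °C; 22 (1.2 equiv), −78 °C; aq NH4Cl
Reagents that add atoms: none
Why: Bromine–lithium exchange at −78 °C gives the aryllithium, which adds 1,2 to the unhindered ynal faster than its ortho silyl group can migrate from oxygen to carbon, and the uncontrolled carbinol centre is erased by the next oxidation.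

**Step 14**
Reactants: 24 the propargylic alcohol
Product: 25 1-[2,4-bis(methoxymethoxy)-3-[(2R)-5-methyl-2-(prop-1-en-2-yl)-5-(triethylsilyloxy)hexyl]-6-(triisopropylsilyloxy)phenyl]-3-[2,4-bis(methoxymethoxy)phenyl]prop-2-yn-1-one
Conditions: activated MnO2 (excess), CH2Cl2, rt
Reagents that add atoms: none
Why: MnO2 oxidation is selective for the benzylic and propargylic carbinol and leaves the alkene, acetals and silyl ethers untouched.

**Step 15**
Reactants: 25 the protected ynone
Product: 27 2-(2,4-dihydroxyphenyl)-7-hydroxy-8-[(2R)-5-hydroxy-5-methyl-2-(prop-1-en-2-yl)hexyl]-5-(triisopropylsilyloxy)-4H-chromen-4-one, via tetraphenol ynone 26 (not isolated)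
Conditions: HCl (0.5 M) in MeOH/THF, 40 °C; evaporate; then K2CO3 (0.5 equiv), acetone, rt
Reagents that add atoms: none
Why: Acid-catalysed acetal exchange with methanol removes the four aryl MOM ethers and the tertiary triethylsilyl ether while the far more acid-stable aryl triisopropylsilyl ether stays, and base then drives the 6-endo-dig oxa-Michael addition of the only free ortho phenol (O8a) onto the ynone, so ring C closes with C8 next to O1 and any β-methoxy enone from the acid stage converges on the same flavone.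

**Step 16**
Reactants: 27 the 5-O-silyl flavone
Product: 28 2-(2,4-dihydroxyphenyl)-5,7-dihydroxy-8-[(2R)-5-hydroxy-5-methyl-2-(prop-1-en-2-yl)hexyl]-4H-chromen-4-one (target)
Conditions: TBAF (1.5 equiv), AcOH (1.5 equiv), THF, 0 °C
Reagents that add atoms: none
Why: Buffered fluoride desilylation cleaves the aryl silyl ether, which is activated by the neighbouring C4 carbonyl, without exposing the polyphenol, the alkene or the tertiary alcohol to acid or strong base.

**Compound list**
1 | phloroglucinol | Oc1cc(O)cc(O)c1 | starting material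
2 | 3,5-bis(methoxymethoxy)phenol | COCOc1cc(O)cc(OCOC)c1 | intermediate
3 | [3,5-bis(methoxymethoxy)phenoxy]triisopropylsilane | COCOc1cc(OCOC)cc(O[Si](C(C)C)(C(C)C)C(C)C)c1 | intermediate
4 | [2,6-bis(methoxymethoxy)-4-(triisopropylsilyloxy)phenyl]lithium | [Li]c1c(OCOC)cc(O[Si](C(C)C)(C(C)C)C(C)C)cc1OCOC | intermediate
5 | 2-bromo-1,3-bis(methoxymethoxy)-5-(triisopropylsilyloxy)benzene | Brc1c(OCOC)cc(O[Si](C(C)C)(C(C)C)C(C)C)cc1OCOC | intermediate
6 | 2-methylbut-3-en-2-ol | C=CC(C)(C)O | starting material
7 | triethyl[(2-methylbut-3-en-2-yl)oxy]silane | C=CC(C)(C)O[Si](CC)(CC)CC | intermediate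
8 | 2-[3-methyl-3-(triethylsilyloxy)butyl]-4,4,5,5-tetramethyl-1,3,2-dioxaborolane | CC1(C)OB(CCC(C)(C)O[Si](CC)(CC)CC)OC1(C)C | intermediate
9 | vinyl bromide | C=CBr | starting material
10 | vinyllithium | [Li]C=C | intermediate
11 | lithium vinylborate of 8 (vinyl and the alkyl group on four-coordinate boron, pinacol retained) | [Li+].C=C[B-]1(CCC(C)(C)O[Si](CC)(CC)CC)OC(C)(C)C(C)(C)O1 | intermediate
12 | 2-[(2R)-1-[2,6-bis(methoxymethoxy)-4-(triisopropylsilyloxy)phenyl]-5-methyl-5-(triethylsilyloxy)hexan-2-yl]-4,4,5,5-tetramethyl-1,3,2-dioxaborolane | CC1(C)OB(OC1(C)C)[C@H](CCC(C)(C)O[Si](CC)(CC)CC)Cc1c(OCOC)cc(O[Si](C(C)C)(C(C)C)C(C)C)cc1OCOC | intermediate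
13 | 2-[(2R)-1-[3-bromo-2,6-bis(methoxymethoxy)-4-(triisopropylsilyloxy)phenyl]-5-methyl-5-(triethylsilyloxy)hexan-2-yl]-4,4,5,5-tetramethyl-1,3,2-dioxaborolane | CC1(C)OB(OC1(C)C)[C@H](CCC(C)(C)O[Si](CC)(CC)CC)Cc1c(OCOC)cc(O[Si](C(C)C)(C(C)C)C(C)C)c(Br)c1OCOC | intermediate
14 | lithium isopropenylborate of 13 (isopropenyl on four-coordinate boron, R at C2'') | [Li+].C=C(C)[B-]1(OC(C)(C)C(C)(C)O1)[C@H](CCC(C)(C)O[Si](CC)(CC)CC)Cc1c(OCOC)cc(O[Si](C(C)C)(C(C)C)C(C)C)c(Br)c1OCOC | intermediate
15 | 2-[(3R)-3-[[3-bromo-2,6-bis(methoxymethoxy)-4-(triisopropylsilyloxy)phenyl]methyl]-1-iodo-2,6-dimethyl-6-(triethylsilyloxy)heptan-2-yl]-4,4,5,5-tetramethyl-1,3,2-dioxaborolane (both epimers at C2) | CC1(C)OB(OC1(C)C)C(C)(CI)[C@H](CCC(C)(C)O[Si](CC)(CC)CC)Cc1c(OCOC)cc(O[Si](C(C)C)(C(C)C)C(C)C)c(Br)c1OCOC | intermediate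
16 | 2-bromo-3,5-bis(methoxymethoxy)-4-[(2R)-5-methyl-2-(prop-1-en-2-yl)-5-(triethylsilyloxy)hexyl]-1-(triisopropylsilyloxy)benzene | C=C(C)[C@H](CCC(C)(C)O[Si](CC)(CC)CC)Cc1c(OCOC)cc(O[Si](C(C)C)(C(C)C)C(C)C)c(Br)c1OCOC | intermediate
17 | 2,4-dihydroxybenzaldehyde | O=Cc1ccc(O)cc1O | starting material
18 | 2,4-bis(methoxymethoxy)benzaldehyde | O=Cc1ccc(OCOC)cc1OCOC | intermediate
19 | 1-ethynyl-2,4-bis(methoxymethoxy)benzene | C#Cc1ccc(OCOC)cc1OCOC | intermediate
20 | lithium [2,4-bis(methoxymethoxy)phenyl]acetylide | [Li]C#Cc1ccc(OCOC)cc1OCOC | intermediate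
21 | lithium 1-(dimethylamino)-3-[2,4-bis(methoxymethoxy)phenyl]prop-2-yn-1-olate | [Li]OC(N(C)C)C#Cc1ccc(OCOC)cc1OCOC | intermediate
22 | 3-[2,4-bis(methoxymethoxy)phenyl]prop-2-ynal | O=CC#Cc1ccc(OCOC)cc1OCOC | intermediate
23 | aryllithium from 16 (lithium in place of bromine, R at C2'') | C=C(C)[C@H](CCC(C)(C)O[Si](CC)(CC)CC)Cc1c(OCOC)cc(O[Si](C(C)C)(C(C)C)C(C)C)c([Li])c1OCOC | intermediate
24 | 1-[2,4-bis(methoxymethoxy)-3-[(2R)-5-methyl-2-(prop-1-en-2-yl)-5-(triethylsilyloxy)hexyl]-6-(triisopropylsilyloxy)phenyl]-3-[2,4-bis(methoxymethoxy)phenyl]prop-2-yn-1-ol (both carbinol epimers) | C=C(C)[C@H](CCC(C)(C)O[Si](CC)(CC)CC)Cc1c(OCOC)cc(O[Si](C(C)C)(C(C)C)C(C)C)c(C(O)C#Cc2ccc(OCOC)cc2OCOC)c1OCOC | intermediate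
25 | 1-[2,4-bis(methoxymethoxy)-3-[(2R)-5-methyl-2-(prop-1-en-2-yl)-5-(triethylsilyloxy)hexyl]-6-(triisopropylsilyloxy)phenyl]-3-[2,4-bis(methoxymethoxy)phenyl]prop-2-yn-1-one | C=C(C)[C@H](CCC(C)(C)O[Si](CC)(CC)CC)Cc1c(OCOC)cc(O[Si](C(C)C)(C(C)C)C(C)C)c(C(=O)C#Cc2ccc(OCOC)cc2OCOC)c1OCOC | intermediate
26 | 1-[2,4-dihydroxy-3-[(2R)-5-hydroxy-5-methyl-2-(prop-1-en-2-yl)hexyl]-6-(triisopropylsilyloxy)phenyl]-3-(2,4-dihydroxyphenyl)prop-2-yn-1-one | C=C(C)[C@H](CCC(C)(C)O)Cc1c(O)cc(O[Si](C(C)C)(C(C)C)C(C)C)c(C(=O)C#Cc2ccc(O)cc2O)c1O | intermediate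
27 | 2-(2,4-dihydroxyphenyl)-7-hydroxy-8-[(2R)-5-hydroxy-5-methyl-2-(prop-1-en-2-yl)hexyl]-5-(triisopropylsilyloxy)-4H-chromen-4-one | C=C(C)[C@H](CCC(C)(C)O)Cc1c(O)cc(O[Si](C(C)C)(C(C)C)C(C)C)c2c(=O)cc(-c3ccc(O)cc3O)oc12 | intermediate
28 | 2-(2,4-dihydroxyphenyl)-5,7-dihydroxy-8-[(2R)-5-hydroxy-5-methyl-2-(prop-1-en-2-yl)hexyl]-4H-chromen-4-one | C=C(C)[C@H](CCC(C)(C)O)Cc1c(O)cc(O)c2c(=O)cc(-c3ccc(O)cc3O)oc12 | target

**Step count and risks**
Total steps: 16. Longest linear sequence: 10 steps (1, 2, 3, 7, 8, 9, 13, 14, 15, 16, from phloroglucinol).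

Step 7. Oxidative addition into the electron-rich, doubly ortho-substituted C–Br bond may be slow, the vinyl group may transfer directly to palladium instead of undergoing the metallate shift, or facial discrimination may be poor. The fallback builds the same secondary boronate by sparteine-mediated lithiation–borylation of a carbamate. It sets out from 5: bromine–lithium exchange (n-BuLi, THF, −78 °C) regenerates aryllithium 4, and a Matteson-type 1,2-shift with 2-(iodomethyl)-4,4,5,5-tetramethyl-1,3,2-dioxaborolane gives 2-[2,6-bis(methoxymethoxy)-4-(triisopropylsilyloxy)benzyl]-4,4,5,5-tetramethyl-1,3,2-dioxaborolane F1. The chain partner comes from γ-butyrolactone and MeMgBr, which give 4-methylpentane-1,4-diol F2; N,N-diisopropylcarbamoyl chloride acylates the primary hydroxyl to 4-hydroxy-4-methylpentyl N,N-diisopropylcarbamate F3, and TESOTf caps the tertiary one to give 4-methyl-4-(triethylsilyloxy)pentyl N,N-diisopropylcarbamate F4. Deprotonation with s-BuLi and (−)-sparteine (Et2O, −78 °C; the antipode if the sense proves opposite) should give the S lithiated carbamate F5. F5 takes up F1 with retention to the boronate complex F6, and on warming the benzyl group migrates with inversion and expels the carbamate, so the fallback comes back to the route at 12.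

Step 15. Protonation of the isopropenyl group can lead to chroman formation through a neighbouring phenol or to double-bond migration that erases C2''; the tertiary carbinol can solvolyse; closure can go 5-exo to the aurone. The fallback avoids protic acid and sets out from 25. TMSOTf with 2,2'-bipyridyl (MeCN, 0 °C) exchanges the four aryl MOM ethers for trimethylsilyl ethers, giving the tetrakis(trimethylsilyl) ether F7, which water hydrolyses to the tetraphenol ynone that still carries both the triethylsilyl and triisopropylsilyl groups F8. K2CO3 in acetone then closes ring C through O8a to the doubly silylated flavone F9, and excess TBAF with AcOH (THF, rt) removes both silyl groups, so the fallback comes back at 28.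

Step 9. The alkenyllithium may exchange with the ring bromide in competition with ate-complex formation, or iodine may attack the electron-rich ring. The fallback reverses the order of halogenation and olefination and sets out from 12. Isopropenyllithium gives the bromine-free lithium isopropenylborate F10, iodine converts it into the bromine-free iodoalkyl boronate F11, and NaOMe gives 1,3-bis(methoxymethoxy)-2-[(2R)-5-methyl-2-(prop-1-en-2-yl)-5-(triethylsilyloxy)hexyl]-5-(triisopropylsilyloxy)benzene F12. NBS (CH2Cl2, −78 °C) then brominates the ring, which is far more nucleophilic than the 1,1-disubstituted alkene, and the fallback comes back at 16.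

**Further compounds**
F1 | step 7 | 2-[2,6-bis(methoxymethoxy)-4-(triisopropylsilyloxy)benzyl]-4,4,5,5-tetramethyl-1,3,2-dioxaborolane | CC1(C)OB(Cc2c(OCOC)cc(O[Si](C(C)C)(C(C)C)C(C)C)cc2OCOC)OC1(C)C
F2 | step 7 | 4-methylpentane-1,4-diol | CC(C)(O)CCCO
F3 | step 7 | 4-hydroxy-4-methylpentyl N,N-diisopropylcarbamate | CC(C)N(C(C)C)C(=O)OCCCC(C)(C)O
F4 | step 7 | 4-methyl-4-(triethylsilyloxy)pentyl N,N-diisopropylcarbamate | CC(C)N(C(C)C)C(=O)OCCCC(C)(C)O[Si](CC)(CC)CC
F5 | step 7 | (S)-1-lithio-4-methyl-4-(triethylsilyloxy)pentyl N,N-diisopropylcarbamate | CC(C)N(C(C)C)C(=O)O[C@@H]([Li])CCC(C)(C)O[Si](CC)(CC)CC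
F6 | step 7 | lithium boronate complex of F5 with F1 (carbamate-bearing carbon and benzyl group on four-coordinate boron) | [Li+].CC(C)N(C(C)C)C(=O)O[C@H](CCC(C)(C)O[Si](CC)(CC)CC)[B-]1(Cc2c(OCOC)cc(O[Si](C(C)C)(C(C)C)C(C)C)cc2OCOC)OC(C)(C)C(C)(C)O1
F7 | step 15 | tetrakis(trimethylsilyl) ether of the ynone (trimethylsilyl in place of each MOM group of 25) | C=C(C)[C@H](CCC(C)(C)O[Si](CC)(CC)CC)Cc1c(O[Si](C)(C)C)cc(O[Si](C(C)C)(C(C)C)C(C)C)c(C(=O)C#Cc2ccc(O[Si](C)(C)C)cc2O[Si](C)(C)C)c1O[Si](C)(C)C
F8 | step 15 | 1-[2,4-dihydroxy-3-[(2R)-5-methyl-2-(prop-1-en-2-yl)-5-(triethylsilyloxy)hexyl]-6-(triisopropylsilyloxy)phenyl]-3-(2,4-dihydroxyphenyl)prop-2-yn-1-one | C=C(C)[C@H](CCC(C)(C)O[Si](CC)(CC)CC)Cc1c(O)cc(O[Si](C(C)C)(C(C)C)C(C)C)c(C(=O)C#Cc2ccc(O)cc2O)c1O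
F9 | step 15 | 2-(2,4-dihydroxyphenyl)-7-hydroxy-8-[(2R)-5-methyl-2-(prop-1-en-2-yl)-5-(triethylsilyloxy)hexyl]-5-(triisopropylsilyloxy)-4H-chromen-4-one | C=C(C)[C@H](CCC(C)(C)O[Si](CC)(CC)CC)Cc1c(O)cc(O[Si](C(C)C)(C(C)C)C(C)C)c2c(=O)cc(-c3ccc(O)cc3O)oc12
F10 | step 9 | lithium isopropenylborate of 12 (isopropenyl on four-coordinate boron, R at C2'') | [Li+].C=C(C)[B-]1(OC(C)(C)C(C)(C)O1)[C@H](CCC(C)(C)O[Si](CC)(CC)CC)Cc1c(OCOC)cc(O[Si](C(C)C)(C(C)C)C(C)C)cc1OCOC
F11 | step 9 | 2-[(3R)-3-[[2,6-bis(methoxymethoxy)-4-(triisopropylsilyloxy)phenyl]methyl]-1-iodo-2,6-dimethyl-6-(triethylsilyloxy)heptan-2-yl]-4,4,5,5-tetramethyl-1,3,2-dioxaborolane (both epimers at C2) | CC1(C)OB(OC1(C)C)C(C)(CI)[C@H](CCC(C)(C)O[Si](CC)(CC)CC)Cc1c(OCOC)cc(O[Si](C(C)C)(C(C)C)C(C)C)cc1OCOC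
F12 | step 9 | 1,3-bis(methoxymethoxy)-2-[(2R)-5-methyl-2-(prop-1-en-2-yl)-5-(triethylsilyloxy)hexyl]-5-(triisopropylsilyloxy)benzene | C=C(C)[C@H](CCC(C)(C)O[Si](CC)(CC)CC)Cc1c(OCOC)cc(O[Si](C(C)C)(C(C)C)C(C)C)cc1OCOC
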